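Time was the setting I turned first: by hand, more of it adds Q for as long as L lasts, but the asked 2.0 min lies beyond the last reading at 80.0 s, and Monday's run gained 1.6 percentage points between 60.0 s and 80.0 s, close to the scatter of 1 point, so I took each answer to be a plateau and looked for what sets its height.

* ranking by amount of Q, in percent of the L charged, from high to low, at 2.0 min (midnight / autumn / spring / dawn / summer)
* the amount of Q, in percent of the L charged of the flask you put first, at 2.0 min
* the amount of Q, in percent of the L charged of the flask you put last, at 2.0 min

| flask | L | Z | G | remark | time |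
|---|---|---|---|---|---|
| Thursday's | 0.10 M | 0.070 M | 2 mM | run made earlier |  |
| Saturday's | 0.10 M | 0.24 M | 2 mM | run made earlier |  |
| Monday's | 0.10 M | 0.18 M | 3 mM | run made earlier |  |
| midnight | 0.030 M | 0.120 M | 8.0 mM |  | 2.0 min |
| autumn | 0.10 M | 0.180 M | 2.0 mM |  | 2.0 min |
| spring | 0.15 M | 0.400 M | 4.0 mM |  | 2.0 min |
| dawn | 0.10 M | 0.180 M | 4.0 mM |  | 2.0 min |
| summer | 0.050 M | 0.250 M | 6.0 mM |  | 2.0 min |

- Thursday's (time / s: Q / %): 10.0: 18.6; 20.0: 32.9; 40.0: 48.7; 60.0: 55.0; 80.0: 61.1
- Saturday's (time / s: Q / %): 10.0: 32.7; 12.0: 35.7; 25.0: 56.5; 40.0: 67.7; 80.0: 71.5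
- Monday's (time / s: Q / %): 15.0: 53.4; 30.0: 68.9; 50.0: 76.6; 60.0: 77.2; 80.0: 78.8

(standard deviation of a reading: 1 percentage point)

- the numbers in the tables scatter by 1 percentage point (one standard deviation)

I expected [Z] to quicken the reaction, and it did: at 10.0 s Saturday's run, with 0.24 M, read 32.7% against 18.6% for Thursday's with 0.070 M, a factor of 1.76 for a factor of 3.43 in [Z], so the order in [Z] looked below one. I set Thursday's run aside, since it held less Z than L, whereas each asked flask holds more Z than L.

I expected [G] to bring speed too, but it seemed to move the plateau as well: Monday's run, with 3 mM, ended at 78.8% and Saturday's, with 2 mM, at 71.5%, although Monday's held less Z.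

No run moved [L], so here I had to reckon. A catalysed path first order in [L], with nothing beside it and with [Z] and [G] held, gives the same yield at any charge of L, so I supposed that a rival path, second order in [L], takes what Q never receives. With [Z] held, the rival's rate over the catalysed rate then goes as [L]/[G], and I defined the waste number, a selectivity factor of my own, as the fraction of charged L lost from Q per unit of the charge ratio [L]/[G]. Saturday's last reading gives 0.00570 and Monday's 0.00636, although the two runs differ in [Z] as well, and the mean of these readings is 0.00603.

Taking one minus the waste number times the ratio, I reckoned midnight at 97.7%, summer at 95.0%, dawn at 84.9%, spring at 77.4% and autumn at 69.8%.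

The forecast differed from my reckoning: it gave midnight > dawn > autumn > summer > spring, with 79.5% first and 65% last, on the ground “So the catalyst is dying.”

The flasks ran midnight > summer > dawn > spring > autumn, with midnight at 97.7% and autumn at 71.8%.

    G ⇌ D (K = 0.400, k = 0.0370 s⁻¹)
    2 L → X (k = 0.190 L mol⁻¹ s⁻¹)
    Z + E ⇌ J (K = 3.30 L mol⁻¹, k = 81.0 L mol⁻¹ s⁻¹)
    L + G → E (k = 41.0 L mol⁻¹ s⁻¹)
    J → G + Q (k = 13.0 s⁻¹)

In autumn at 2.00 min, X held 28.2% of the L charged, beside Q. The waste number of 0.00603 had given autumn 69.8%, and it gives the same for the neighbouring flask, which differs from autumn by holding 0.072 M of Z, less than its L. That neighbour gave 63.1%, and at its end 12% of its Z stood unbound.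

The earlier runs and the new flask were computed for an exercise; scatter was added.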